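Retrosynthesis: remove six MOM ethers, then cut C2–C1' (ring B off a chromone), O1–C2 and C2–C3 (ring C), C4a–C4, the three ring C'' bonds C4a''–C4'', C4''–C3'' and O1''–C2'', and last the biaryl bond C6–C8''.
Forward: rings A and A'', both from phloroglucinol, are joined first; ring C'' closes next, ring C follows as a chromone, and ring B is attached last.
Enabling feature: the pyranone ring C'' (O1'', C2'', C3'', C4'', C4a'', C8a'') is fused to ring A'' along C4a''–C8a'', and C8a'', which carries O1'', is the neighbour of the axis carbon C8''. A ring A'' with its only free OH on C8a'' and an iodine on C4a'' can therefore be annulated with CO and an arylacetylene in just one, 8-linked, orientation.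
On ring A the oxygen para to the axis (the future O1) is the only one held as a benzyl ether, so ring C can close only to the 6-linked isomer.
Stereochemistry: the single stereocentre C2 (S) comes from a ligand-controlled rhodium-catalysed 1,4-addition of the ring B boronic acid to the Re face of C2 of the chromone. It is made in the penultimate step and sees only mild acid afterwards.
Key step: step 10

Assumption: the target structure defines only C2, so the C6–C8'' axis is left undefined; from 21 onward hindered rotation may give atropisomers, and all of them count as the numbered compound.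

Step 1
Reactants: 1 phloroglucinol
Product: 2 3,5-bis(methoxymethoxy)phenol
Conditions: NaH (2.0 equiv), MOMCl (2.0 equiv), DMF, 0 °C to rt
Reagents that add atoms: chloromethyl methyl ether (MOMCl), COCCl
Why: Williamson-type O-alkylation of the sodium phenoxide by the chloromethyl ether; the three hydroxyls of 1 are equivalent, so two equivalents of base and MOMCl should favour the bis-ether, which chromatography separates from the mono- and tris-ethers.

Step 2
Reactants: 2 3,5-bis(methoxymethoxy)phenol
Product: 3 1-(benzyloxy)-3,5-bis(methoxymethoxy)benzene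
Conditions: BnBr, K2CO3, DMF, rt
Reagents that add atoms: benzyl bromide, BrCc1ccccc1
Why: Williamson ether synthesis on the single free phenol, which marks the oxygen that will lie para to the axis (the future O1) with a group orthogonal to MOM and stable to hot hydroxide.

Step 3
Reactants: 2 3,5-bis(methoxymethoxy)phenol
Product: 4 3,5-bis(methoxymethoxy)phenyl N,N-diethylcarbamate
Conditions: Et2NC(O)Cl, K2CO3, MeCN, reflux
Reagents that add atoms: N,N-diethylcarbamoyl chloride, CCN(CC)C(=O)Cl
Why: O-Carbamoylation (nucleophilic acyl substitution) of the same phenol puts on the future O1'' the strongest oxygen-based director for ortho-lithiation, one that ranks above the MOM ethers.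

Step 4
Reactants: 4 3,5-bis(methoxymethoxy)phenyl N,N-diethylcarbamate
Product: 6 2-iodo-3,5-bis(methoxymethoxy)phenyl N,N-diethylcarbamate, via aryllithium 5 (not isolated)
Conditions: s-BuLi, TMEDA, THF, −78 °C; then I2, THF, −78 °C to rt
Reagents that add atoms: iodine, II
Why: Directed ortho-metalation: s-BuLi–TMEDA is bound by the carbamate and removes one of the two equivalent hydrogens that sit between the carbamate and an OMOM group, and iodine traps the aryllithium at −78 °C before an anionic Fries shift can set in.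

Step 5
Reactants: 3 1-(benzyloxy)-3,5-bis(methoxymethoxy)benzene; 6 2-iodo-3,5-bis(methoxymethoxy)phenyl N,N-diethylcarbamate
Product: 9 4'-(benzyloxy)-2',4,6,6'-tetrakis(methoxymethoxy)biphenyl-2-yl N,N-diethylcarbamate, via aryllithium 7 (not isolated), via arylzinc chloride 8 (not isolated)
Conditions: 3 (1.5 equiv), n-BuLi, THF, 0 °C; ZnCl2, 0 °C to rt; then 6, Pd2(dba)3 (2 mol %), RuPhos (2-dicyclohexylphosphino-2',6'-diisopropoxybiphenyl, 8 mol %), THF, 70 °C
Reagents that add atoms: none
Why: Directed ortho-metalation of 3 at the carbon between its two OMOM groups (doubly chelated, unlike the sites next to the weakly directing OBn), transmetalation to zinc and Negishi coupling with 6, for which bulky electron-rich biarylphosphines are an established answer to tetra-ortho-substituted biaryls and which avoids the protodeboronation typical of 2,6-dialkoxyarylboronic acids.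

Step 6
Reactants: 9 4'-(benzyloxy)-2',4,6,6'-tetrakis(methoxymethoxy)biphenyl-2-yl N,N-diethylcarbamate
Product: 11 4'-(benzyloxy)-3-iodo-2',4,6,6'-tetrakis(methoxymethoxy)biphenyl-2-yl N,N-diethylcarbamate, via aryllithium 10 (not isolated)
Conditions: s-BuLi, TMEDA, THF, −78 °C; then I2, THF, −78 °C to rt
Reagents that add atoms: iodine, II
Why: Directed ortho-metalation: the carbamate has a single ortho hydrogen left (on the future C4a''), which also adjoins an OMOM group, so complex-induced deprotonation at −78 °C and an iodine quench should place the halogen there.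

Step 7
Reactants: 11 4'-(benzyloxy)-3-iodo-2',4,6,6'-tetrakis(methoxymethoxy)biphenyl-2-yl N,N-diethylcarbamate
Product: 12 4'-(benzyloxy)-3-iodo-2',4,6,6'-tetrakis(methoxymethoxy)biphenyl-2-ol
Conditions: NaOH (excess), EtOH–H2O, reflux; then aq NH4Cl
Reagents that add atoms: none
Why: Basic hydrolysis of the aryl carbamate (acyl substitution at a hindered carbonyl, hence excess hydroxide at reflux), to which MOM ethers, the benzyl ether and the electron-rich aryl iodide are inert.

Step 8
Reactants: 13 4-hydroxybenzaldehyde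
Product: 14 4-(methoxymethoxy)benzaldehyde
Conditions: MOMCl, K2CO3, acetone, rt
Reagents that add atoms: chloromethyl methyl ether (MOMCl), COCCl
Why: Williamson-type O-alkylation of the acidic para-formyl phenol, a routine MOM protection.

Step 9
Reactants: 14 4-(methoxymethoxy)benzaldehyde
Product: 15 1-ethynyl-4-(methoxymethoxy)benzene
Conditions: dimethyl (1-diazo-2-oxopropyl)phosphonate, K2CO3, MeOH, rt
Reagents that add atoms: dimethyl (1-diazo-2-oxopropyl)phosphonate, COP(=O)(OC)C(=[N+]=[N-])C(C)=O
Why: Seyferth–Gilbert homologation in its Ohira–Bestmann form, in which methanolysis frees the diazomethylphosphonate anion, this olefinates the aldehyde, and loss of N2 with a 1,2-hydrogen shift gives the terminal alkyne under conditions harmless to the MOM ether.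

Step 10
Reactants: 12 4'-(benzyloxy)-3-iodo-2',4,6,6'-tetrakis(methoxymethoxy)biphenyl-2-ol; 15 1-ethynyl-4-(methoxymethoxy)benzene; 16 carbon monoxide
Product: 19 8-[4-(benzyloxy)-2,6-bis(methoxymethoxy)phenyl]-5,7-bis(methoxymethoxy)-2-[4-(methoxymethoxy)phenyl]-4H-chromen-4-one, via ynone 17 (not isolated), via enaminone 18 (not isolated)
Conditions: PdCl2(PPh3)2 (5 mol %), CO (10 bar), 15 (1.5 equiv), Et2NH, 100 °C, autoclave, no copper salt
Reagents that add atoms: none
Why: The cycle should start with oxidative addition of the C4a''–I bond of 12 to zerovalent palladium (generated in situ from PdCl2(PPh3)2); insertion of CO then turns the aryl into an aroyl ligand on divalent palladium, the amine hands over the acetylide of 15, and reductive elimination releases ynone 17 with the new bonds C4a''–C4'' and C4''–C3''. Conjugate addition of Et2NH at C2'' converts 17 into enaminone 18, whose amino group is then exchanged for the neighbouring C8a'' oxygen by addition–elimination; this forges O1''–C2'' and shuts ring C'', 6-endo-trig on 18 and 6-endo-dig in the formal sense on 17. The closest known reaction type is the palladium-catalysed carbonylative annulation of ortho-iodophenols with terminal arylacetylenes to flavones, applied here to a more crowded iodophenol. No stereocentre is created. The step needs 6-endo rather than 5-exo (aurone) closure, which the amine secures because in 18 only C2'' remains electrophilic, and it needs closure through O1'' rather than the C5'' oxygen, which the substrate secures because C8a''–OH is the only free hydroxyl while C5''–O is a MOM ether. It also needs CO uptake to outrun direct alkynylation (which would end in a benzofuran), and CO pressure, the absence of copper and the crowded, electron-rich aryl–palladium bond should all favour that.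

Step 11
Reactants: 19 8-[4-(benzyloxy)-2,6-bis(methoxymethoxy)phenyl]-5,7-bis(methoxymethoxy)-2-[4-(methoxymethoxy)phenyl]-4H-chromen-4-one
Product: 20 8-[4-hydroxy-2,6-bis(methoxymethoxy)phenyl]-5,7-bis(methoxymethoxy)-2-[4-(methoxymethoxy)phenyl]-4H-chromen-4-one
Conditions: H2 (1 atm), 10% Pd/C, EtOAc–MeOH, rt
Reagents that add atoms: none
Why: Catalytic hydrogenolysis of the aryl benzyl ether, which at balloon pressure is known to spare the conjugated C2''–C3'' double bond of flavones and leaves MOM ethers untouched.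

Step 12
Reactants: 20 8-[4-hydroxy-2,6-bis(methoxymethoxy)phenyl]-5,7-bis(methoxymethoxy)-2-[4-(methoxymethoxy)phenyl]-4H-chromen-4-one
Product: 21 8-[4-hydroxy-3-iodo-2,6-bis(methoxymethoxy)phenyl]-5,7-bis(methoxymethoxy)-2-[4-(methoxymethoxy)phenyl]-4H-chromen-4-one
Conditions: NIS (1.0 equiv), CH2Cl2, −20 to 0 °C, dark
Reagents that add atoms: N-iodosuccinimide, O=C1CCC(=O)N1I
Why: Electrophilic aromatic iodination: the free phenol makes ring A by far the most nucleophilic ring, its para position is blocked by the axis and its two ortho positions are equivalent, so one equivalent of NIS at low temperature should give the mono-iodide at the future C4a.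

Step 13
Reactants: 21 8-[4-hydroxy-3-iodo-2,6-bis(methoxymethoxy)phenyl]-5,7-bis(methoxymethoxy)-2-[4-(methoxymethoxy)phenyl]-4H-chromen-4-one
Product: 23 8-[3-acetyl-4-hydroxy-2,6-bis(methoxymethoxy)phenyl]-5,7-bis(methoxymethoxy)-2-[4-(methoxymethoxy)phenyl]-4H-chromen-4-one, via enol ether 22 (not isolated)
Conditions: CH2=C(OEt)SnBu3, PdCl2(PPh3)2 (5 mol %), toluene, 100 °C; then 0.5 M HCl, THF, 0 °C
Reagents that add atoms: tributyl(1-ethoxyvinyl)stannane, C=C(OCC)[Sn](CCCC)(CCCC)CCCC; water, O
Why: Stille coupling of the aryl iodide with the 1-ethoxyvinylstannane places a masked acetyl group on C4a without acid or strong base, and cold dilute acid hydrolyses the enol ether far faster than it attacks aryl MOM ethers.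

Step 14
Reactants: 23 8-[3-acetyl-4-hydroxy-2,6-bis(methoxymethoxy)phenyl]-5,7-bis(methoxymethoxy)-2-[4-(methoxymethoxy)phenyl]-4H-chromen-4-one
Product: 25 6-{5,7-bis(methoxymethoxy)-2-[4-(methoxymethoxy)phenyl]-4-oxo-4H-chromen-8-yl}-5,7-bis(methoxymethoxy)-4H-chromen-4-one, via enaminone 24 (not isolated)
Conditions: Me2NCH(OMe)2, toluene, 100 °C; concentrate; then TsOH·H2O (1.0 equiv), CH2Cl2, rt
Reagents that add atoms: N,N-dimethylformamide dimethyl acetal, COC(OC)N(C)C
Why: Enaminone route to chromones: the methyl ketone condenses with the amide acetal, and on protonation the C8a hydroxyl, the only free oxygen beside the acyl group, adds to C2 and expels dimethylamine (6-endo addition–elimination), the freed amine consuming the acid so that the MOM ethers persist and the 6-linkage is fixed.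

Step 15
Reactants: 25 6-{5,7-bis(methoxymethoxy)-2-[4-(methoxymethoxy)phenyl]-4-oxo-4H-chromen-8-yl}-5,7-bis(methoxymethoxy)-4H-chromen-4-one; 26 [4-(methoxymethoxy)phenyl]boronic acid
Product: 27 (2S)-6-{5,7-bis(methoxymethoxy)-2-[4-(methoxymethoxy)phenyl]-4-oxo-4H-chromen-8-yl}-5,7-bis(methoxymethoxy)-2-[4-(methoxymethoxy)phenyl]-2,3-dihydro-4H-chromen-4-one
Conditions: 26 (3 equiv), [Rh(OH)(cod)]2 (2.5 mol %), (S)-MeO-F12-BIPHEP ((S)-2,2'-bis[bis(3,4,5-trifluorophenyl)phosphino]-6,6'-dimethoxybiphenyl, 5.5 mol %), CH2Cl2–H2O (10:1), rt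
Reagents that add atoms: none
Why: Rhodium-catalysed asymmetric 1,4-addition of an arylboronic acid to a chromone (Hayashi–Miyaura reaction): the aryl–rhodium species held by the electron-poor (S)-biaryl bisphosphine should add to the Re face of C2, the same spatial face that (S)-ligands of this class select on cyclic enones, which sets (2S) under ligand control, while the 2-aryl-substituted enone of the flavone half is too hindered to react and the base-free medium at room temperature avoids ring opening of the flavanone.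

Step 16
Reactants: 27 (2S)-hexakis-MOM ether
Product: 28 (2S)-6-[5,7-dihydroxy-2-(4-hydroxyphenyl)-4-oxo-4H-chromen-8-yl]-5,7-dihydroxy-2-(4-hydroxyphenyl)-2,3-dihydro-4H-chromen-4-one (CNP0154104.1)
Conditions: HCl (1.25 M in MeOH), 40 °C; work-up kept below pH 7
Reagents that add atoms: none
Why: Acid-catalysed acetal exchange with methanol removes all six MOM groups as dimethoxymethane, and C2 should stay intact because flavanones open to chalcones, and so racemise or drift to the 8-linked isomer, under basic rather than mildly acidic conditions.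

Compound list
1 | phloroglucinol (benzene-1,3,5-triol) | Oc1cc(O)cc(O)c1 | starting material
2 | 3,5-bis(methoxymethoxy)phenol | COCOc1cc(O)cc(OCOC)c1 | intermediate
3 | 1-(benzyloxy)-3,5-bis(methoxymethoxy)benzene | COCOc1cc(OCOC)cc(OCc2ccccc2)c1 | intermediate
4 | 3,5-bis(methoxymethoxy)phenyl N,N-diethylcarbamate | CCN(CC)C(=O)Oc1cc(OCOC)cc(OCOC)c1 | intermediate
5 | 2-lithio-3,5-bis(methoxymethoxy)phenyl N,N-diethylcarbamate (not isolated) | CCN(CC)C(=O)Oc1cc(OCOC)cc(OCOC)c1[Li] | intermediate
6 | 2-iodo-3,5-bis(methoxymethoxy)phenyl N,N-diethylcarbamate | CCN(CC)C(=O)Oc1cc(OCOC)cc(OCOC)c1I | intermediate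
7 | [4-(benzyloxy)-2,6-bis(methoxymethoxy)phenyl]lithium (not isolated) | [Li]c1c(OCOC)cc(OCc2ccccc2)cc1OCOC | intermediate
8 | [4-(benzyloxy)-2,6-bis(methoxymethoxy)phenyl]zinc chloride (not isolated) | Cl[Zn]c1c(OCOC)cc(OCc2ccccc2)cc1OCOC | intermediate
9 | 4'-(benzyloxy)-2',4,6,6'-tetrakis(methoxymethoxy)biphenyl-2-yl N,N-diethylcarbamate | CCN(CC)C(=O)Oc1cc(OCOC)cc(OCOC)c1-c1c(OCOC)cc(OCc2ccccc2)cc1OCOC | intermediate
10 | 3-lithio derivative of 9, lithium between the carbamate and the 4-OMOM group (not isolated) | CCN(CC)C(=O)Oc1c([Li])c(OCOC)cc(OCOC)c1-c1c(OCOC)cc(OCc2ccccc2)cc1OCOC | intermediate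
11 | 4'-(benzyloxy)-3-iodo-2',4,6,6'-tetrakis(methoxymethoxy)biphenyl-2-yl N,N-diethylcarbamate | CCN(CC)C(=O)Oc1c(I)c(OCOC)cc(OCOC)c1-c1c(OCOC)cc(OCc2ccccc2)cc1OCOC | intermediate
12 | 4'-(benzyloxy)-3-iodo-2',4,6,6'-tetrakis(methoxymethoxy)biphenyl-2-ol (key-step precursor) | Oc1c(I)c(OCOC)cc(OCOC)c1-c1c(OCOC)cc(OCc2ccccc2)cc1OCOC | intermediate
13 | 4-hydroxybenzaldehyde | O=Cc1ccc(O)cc1 | starting material
14 | 4-(methoxymethoxy)benzaldehyde | COCOc1ccc(C=O)cc1 | intermediate
15 | 1-ethynyl-4-(methoxymethoxy)benzene | C#Cc1ccc(OCOC)cc1 | intermediate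
16 | carbon monoxide | [C-]#[O+] | starting material
17 | 1-[4'-(benzyloxy)-2-hydroxy-2',4,6,6'-tetrakis(methoxymethoxy)biphenyl-3-yl]-3-[4-(methoxymethoxy)phenyl]prop-2-yn-1-one (not isolated) | O=C(C#Cc1ccc(OCOC)cc1)c1c(O)c(-c2c(OCOC)cc(OCc3ccccc3)cc2OCOC)c(OCOC)cc1OCOC | intermediate
18 | 3-(diethylamino) enaminone from 17 and Et2NH, double-bond geometry not defined (not isolated) | CCN(CC)C(=CC(=O)c1c(O)c(-c2c(OCOC)cc(OCc3ccccc3)cc2OCOC)c(OCOC)cc1OCOC)c1ccc(OCOC)cc1 | intermediate
19 | 8-[4-(benzyloxy)-2,6-bis(methoxymethoxy)phenyl]-5,7-bis(methoxymethoxy)-2-[4-(methoxymethoxy)phenyl]-4H-chromen-4-one (key-step product) | O=c1cc(-c2ccc(OCOC)cc2)oc2c(-c3c(OCOC)cc(OCc4ccccc4)cc3OCOC)c(OCOC)cc(OCOC)c12 | intermediate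
20 | 8-[4-hydroxy-2,6-bis(methoxymethoxy)phenyl]-5,7-bis(methoxymethoxy)-2-[4-(methoxymethoxy)phenyl]-4H-chromen-4-one | O=c1cc(-c2ccc(OCOC)cc2)oc2c(-c3c(OCOC)cc(O)cc3OCOC)c(OCOC)cc(OCOC)c12 | intermediate
21 | 8-[4-hydroxy-3-iodo-2,6-bis(methoxymethoxy)phenyl]-5,7-bis(methoxymethoxy)-2-[4-(methoxymethoxy)phenyl]-4H-chromen-4-one | O=c1cc(-c2ccc(OCOC)cc2)oc2c(-c3c(OCOC)cc(O)c(I)c3OCOC)c(OCOC)cc(OCOC)c12 | intermediate
22 | 8-[3-(1-ethoxyvinyl)-4-hydroxy-2,6-bis(methoxymethoxy)phenyl] analogue of 21 (not isolated) | O=c1cc(-c2ccc(OCOC)cc2)oc2c(-c3c(OCOC)cc(O)c(C(=C)OCC)c3OCOC)c(OCOC)cc(OCOC)c12 | intermediate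
23 | 8-[3-acetyl-4-hydroxy-2,6-bis(methoxymethoxy)phenyl]-5,7-bis(methoxymethoxy)-2-[4-(methoxymethoxy)phenyl]-4H-chromen-4-one | CC(=O)c1c(O)cc(OCOC)c(-c2c(OCOC)cc(OCOC)c3c(=O)cc(-c4ccc(OCOC)cc4)oc23)c1OCOC | intermediate
24 | (E)-3-(dimethylamino)acryloyl analogue of 23 (not isolated) | CN(C)/C=C/C(=O)c1c(O)cc(OCOC)c(-c2c(OCOC)cc(OCOC)c3c(=O)cc(-c4ccc(OCOC)cc4)oc23)c1OCOC | intermediate
25 | 6-{5,7-bis(methoxymethoxy)-2-[4-(methoxymethoxy)phenyl]-4-oxo-4H-chromen-8-yl}-5,7-bis(methoxymethoxy)-4H-chromen-4-one | O=c1ccoc2cc(OCOC)c(-c3c(OCOC)cc(OCOC)c4c(=O)cc(-c5ccc(OCOC)cc5)oc34)c(OCOC)c12 | intermediate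
26 | [4-(methoxymethoxy)phenyl]boronic acid | COCOc1ccc(B(O)O)cc1 | starting material
27 | (2S)-hexakis-MOM ether of the target | O=C1C[C@@H](c2ccc(OCOC)cc2)Oc2cc(OCOC)c(-c3c(OCOC)cc(OCOC)c4c(=O)cc(-c5ccc(OCOC)cc5)oc34)c(OCOC)c21 | intermediate
28 | (2S)-6-[5,7-dihydroxy-2-(4-hydroxyphenyl)-4-oxo-4H-chromen-8-yl]-5,7-dihydroxy-2-(4-hydroxyphenyl)-2,3-dihydro-4H-chromen-4-one, CNP0154104.1 | O=C1C[C@@H](c2ccc(O)cc2)Oc2cc(O)c(-c3c(O)cc(O)c4c(=O)cc(-c5ccc(O)cc5)oc34)c(O)c21 | target

Total step count: 16.
Longest linear sequence: 13 steps (1, 3, 4, 5, 6, 7, 10, 11, 12, 13, 14, 15, 16).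

Steps most likely to fail

Step 10.
- **What may go wrong:** Palladium may insert slowly into the doubly flanked C–I bond. Alkynylation may occur before CO uptake and be followed by closure to a benzofuran. Diethylamine may capture the aroyl–palladium species as an amide, or the iodine may be lost reductively.
- **Fallback:** It sets out from 12 and 15 and returns at 19, reaching the same ynone by carbonyl addition instead of carbonylation.
  - Compound 12 is silylated (TBSCl, imidazole, DMF) to the silyl ether F1.
  - Iodine–magnesium exchange (iPrMgCl·LiCl, THF, 0 °C) gives the arylmagnesium chloride F2.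
  - F2 is added to 3-[4-(methoxymethoxy)phenyl]prop-2-ynal F4, itself made from 15 through the lithium acetylide F3 (n-BuLi, THF, −78 °C, then DMF).
  - The resulting racemic propargylic alcohol F5 is oxidised with MnO2 to the silylated ynone F6.
  - TBAF frees 17, and Et2NH in EtOH closes it through 18 to 19.

Step 6.
- **What may go wrong:** Lithiation may compete at C6'' between the two OMOM groups or on ring A. The benzylic CH2 may be deprotonated, or an anionic Fries shift may start on warming.
- **Fallback:** It sets out from 9 and returns at 12, replacing deprotonation by electrophilic substitution.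
  - The carbamate is hydrolysed first (NaOH, EtOH–H2O, reflux) to the biaryl phenol F7.
  - The phenoxide ring, now the most nucleophilic one, is iodinated with I2 and NaHCO3 in THF–H2O at 0 °C. Attack is expected at the less crowded position ortho to the hydroxyl rather than between the two OMOM groups, which gives 12.

Step 15.
- **What may go wrong:** Carborhodation of the electron-rich 5,7-dioxygenated chromone may be slow and protodeboronation may outrun it. One sense of the axis may be mismatched with the ligand. Reversible ring opening of the flavanone may erode the enantiomeric purity. Should the sense of induction prove opposite, the (R)-ligand takes the place of the (S)-ligand.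
- **Fallback:** It sets out from 23 and 14 and returns at 27, forming O1–C2 instead of C2–C1' in the stereo-defining event.
  - Claisen–Schmidt condensation (KOH, EtOH, rt) gives the 2'-hydroxychalcone F8.
  - An intramolecular asymmetric oxa-Michael addition closes ring C through O1, the only free oxygen beside the carbonyl. The catalyst is a bifunctional 9-amino-9-deoxy-epi-cinchona thiourea (10 mol %, toluene, rt), taken from the pseudoenantiomeric series that gives (2S).

Further compounds
F1 | step 10 | tert-butyldimethylsilyl ether of 12 | CC(C)(C)[Si](C)(C)Oc1c(I)c(OCOC)cc(OCOC)c1-c1c(OCOC)cc(OCc2ccccc2)cc1OCOC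
F2 | step 10 | arylmagnesium chloride from F1 (MgCl in place of I) | CC(C)(C)[Si](C)(C)Oc1c([Mg]Cl)c(OCOC)cc(OCOC)c1-c1c(OCOC)cc(OCc2ccccc2)cc1OCOC
F3 | step 10 | lithium [4-(methoxymethoxy)phenyl]acetylide | [Li]C#Cc1ccc(OCOC)cc1
F4 | step 10 | 3-[4-(methoxymethoxy)phenyl]prop-2-ynal | O=CC#Cc1ccc(OCOC)cc1
F5 | step 10 | racemic 1-[4'-(benzyloxy)-2-(tert-butyldimethylsilyloxy)-2',4,6,6'-tetrakis(methoxymethoxy)biphenyl-3-yl]-3-[4-(methoxymethoxy)phenyl]prop-2-yn-1-ol | OC(C#Cc1ccc(OCOC)cc1)c1c(O[Si](C)(C)C(C)(C)C)c(-c2c(OCOC)cc(OCc3ccccc3)cc2OCOC)c(OCOC)cc1OCOC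
F6 | step 10 | tert-butyldimethylsilyl ether of ynone 17 | O=C(C#Cc1ccc(OCOC)cc1)c1c(O[Si](C)(C)C(C)(C)C)c(-c2c(OCOC)cc(OCc3ccccc3)cc2OCOC)c(OCOC)cc1OCOC
F7 | step 6 | 4'-(benzyloxy)-2',4,6,6'-tetrakis(methoxymethoxy)biphenyl-2-ol | Oc1cc(OCOC)cc(OCOC)c1-c1c(OCOC)cc(OCc2ccccc2)cc1OCOC
F8 | step 15 | (E)-2'-hydroxychalcone from 23 and 14 | COCOc1ccc(/C=C/C(=O)c2c(O)cc(OCOC)c(-c3c(OCOC)cc(OCOC)c4c(=O)cc(-c5ccc(OCOC)cc5)oc34)c2OCOC)cc1
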